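## Retrosynthetic overview
1. The only ring to build is the 1,4-dioxane. It is closed last, in one operation, from two C6–C3 units, in the order of the plant oxidative coupling: 8–O–4′ bond first, then 7–O–3′ bond.
2. This disconnects to the hydroxy-o-quinone of (E)-3,4,5-trihydroxycinnamaldehyde and (E)-3,4,5-trimethoxycinnamyl alcohol. The monolignol is used already O-methylated, so no late differentiation of phenols is needed. A chiral Brønsted acid sets both stereocentres in this step.
3. (E)-3,4,5-Trihydroxycinnamaldehyde comes from 3,4,5-trihydroxybenzaldehyde and Ph3P=CHCHO by a protecting-group-free Wittig reaction.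
4. (E)-3,4,5-Trimethoxycinnamyl alcohol comes from methyl (E)-3,4,5-trimethoxycinnamate by DIBAL-H reduction.

Assumption: the sense of induction of the chiral phosphoric acid cannot be predicted with certainty. (R)-TRIP is written, and the equally available (S)-antipode replaces it if a first run (chiral HPLC/CD) shows the (2R,3R) series.

## Route

Step 1
Reactants: 1 methyl (E)-3-(3,4,5-trimethoxyphenyl)prop-2-enoate
Product: 2 (E)-3-(3,4,5-trimethoxyphenyl)prop-2-en-1-ol
Conditions: DIBAL-H (2.5 equiv), CH2Cl2, −78 → 0 °C; aq. Rochelle salt work-up (no acid)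
Reagents that add atoms: none
Why: DIBAL-H reduces the conjugated ester by two 1,2-hydride deliveries (ester-to-allylic-alcohol reduction) without touching the alkene, so the E geometry of 1 is kept and no stereocentre is formed.

Step 2
Reactants: 3 3,4,5-trihydroxybenzaldehyde; 4 (triphenylphosphoranylidene)acetaldehyde
Product: 5 (E)-3-(3,4,5-trihydroxyphenyl)prop-2-enal
Conditions: 4 (1.1 equiv, in portions), THF, 65 °C, Ar, 24 h
Reagents that add atoms: (triphenylphosphoranylidene)acetaldehyde, O=CC=P(c1ccccc1)(c1ccccc1)c1ccccc1
Why: This is a Wittig olefination with a stabilised formyl ylide, which gives the E-enal; the ylide is too weakly basic in THF to be quenched by the phenols, near-stoichiometric ylide limits a second homologation, and no stereocentre is formed.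

Step 3
Reactants: 5 (E)-3-(3,4,5-trihydroxyphenyl)prop-2-enal; 2 (E)-3-(3,4,5-trimethoxyphenyl)prop-2-en-1-ol (2.0 equiv)
Product: 7 (E)-3-[(2S,3S)-8-hydroxy-2-(hydroxymethyl)-3-(3,4,5-trimethoxyphenyl)-2,3-dihydro-1,4-benzodioxin-6-yl]prop-2-enal, via hydroxy-o-quinone 6 (not isolated)
Conditions: 5, PhI(OAc)2 (1.0 equiv), 4 Å MS, CH2Cl2–MeCN 3:1, −40 °C, 10 min; then 2, (R)-TRIP (10 mol %), −40 °C, 24 h
Reagents that add atoms: none
Why: Proposed new method: PhI(OAc)2 dehydrogenates the pyrogallol to 6 (known catechol-to-o-quinone oxidation) before 2 is added, so neither 2 nor 7 meets the oxidant; the chiral acid then protonates or H-bonds the vinylogous-acid carbonyl of 6, so the complex behaves as a symmetric 2,6-dihydroxyphenoxenium phosphate whose only electrophilic oxygen is O-4′; the nucleophilic C-8 of 2, held to the phosphoryl oxygen through its CH2OH, attacks that oxygen on one alkene face and sets C-2 (S); the resulting 3,4,5-trimethoxybenzyl cation, the O-methyl analogue of the biosynthetic quinone methide, is closed on the same face by either of the two equivalent flanking OH groups to give the diequatorial trans ring and set C-3 (S), and the unused OH becomes the 8-OH; overall this is an asynchronous inverse-electron-demand oxa-Diels–Alder reaction, and the closest known reaction types are the thermal, racemic, regio- and trans-selective hetero-Diels–Alder reaction of 3-alkoxy-o-quinones with O-protected sinapyl alcohols and the chiral-phosphoric-acid-catalysed tandem oxidation/formal cycloaddition of quinone (mono)imines with styrenes and enecarbamates.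

## Compound list
1 | methyl (E)-3-(3,4,5-trimethoxyphenyl)prop-2-enoate | COC(=O)/C=C/c1cc(OC)c(OC)c(OC)c1 | starting material
2 | (E)-3-(3,4,5-trimethoxyphenyl)prop-2-en-1-ol | COc1cc(/C=C/CO)cc(OC)c1OC | intermediate
3 | 3,4,5-trihydroxybenzaldehyde | O=Cc1cc(O)c(O)c(O)c1 | starting material
4 | (triphenylphosphoranylidene)acetaldehyde | O=CC=P(c1ccccc1)(c1ccccc1)c1ccccc1 | starting material
5 | (E)-3-(3,4,5-trihydroxyphenyl)prop-2-enal | O=C/C=C/c1cc(O)c(O)c(O)c1 | intermediate
6 | (E)-3-(5-hydroxy-3,4-dioxocyclohexa-1,5-dien-1-yl)prop-2-enal (not isolated) | O=C/C=C/C1=CC(=O)C(=O)C(O)=C1 | intermediate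
7 | (E)-3-[(2S,3S)-8-hydroxy-2-(hydroxymethyl)-3-(3,4,5-trimethoxyphenyl)-2,3-dihydro-1,4-benzodioxin-6-yl]prop-2-enal | COc1cc([C@@H]2Oc3cc(/C=C/C=O)cc(O)c3O[C@H]2CO)cc(OC)c1OC | target

## Summary
Total step count: 3. Longest linear sequence: 2 (3 → 5 → 7, or 1 → 2 → 7).

**Most likely to fail: step 3.** Several H-bonding modes between the acid, 6 and 2 may compete and lower the ee. Quinone 6 may self-condense (purpurogallin type). Alkene 2 may add through carbon, by a [3+2] or carbo-Diels–Alder path, instead of through oxygen.

The fallback gives up catalyst control of configuration and resolves the racemate.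
- It sets out from 5 and 2. The same PhI(OAc)2 oxidation to 6 is followed by cycloaddition with achiral diphenyl phosphate (10 mol %) from −40 °C to rt.
- This gives the trans-benzodioxane as a racemate: 7 together with its mirror image (E)-3-[(2R,3R)-8-hydroxy-2-(hydroxymethyl)-3-(3,4,5-trimethoxyphenyl)-2,3-dihydro-1,4-benzodioxin-6-yl]prop-2-enal F1.
- Kinetic resolution with immobilised Candida antarctica lipase B and vinyl acetate (MTBE–acetone, 40 °C, stopped near 50 % conversion) acylates only the primary alcohol.
- By analogy with the lipase resolution of flavonolignan 2-aryl-3-hydroxymethylbenzodioxanes, the (2S,3S) series is expected to react faster. It gives [(2S,3S)-8-hydroxy-6-[(E)-3-oxoprop-1-enyl]-3-(3,4,5-trimethoxyphenyl)-2,3-dihydro-1,4-benzodioxin-2-yl]methyl acetate F2.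
- F2 is separated from unreacted F1 by chromatography. It is deacetylated with the same lipase and n-butanol (MTBE, 40 °C), which acts as a second enantiomer-selective pass. The fallback comes back to the route at 7.

**Second: step 2.** The para-hydroxy aldehyde is a poor electrophile, enal 5 can be homologated again to the dienal, and the free pyrogallol is air-sensitive on prolonged heating.

The fallback postpones the olefination until after ring formation.
- It sets out from 3 and 2. Compound 3 is oxidised with PhI(OAc)2 under the step 3 conditions to 5-hydroxy-3,4-dioxocyclohexa-1,5-diene-1-carbaldehyde F3.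
- F3 is used in situ with 2 and (R)-TRIP. It gives (2S,3S)-8-hydroxy-2-(hydroxymethyl)-3-(3,4,5-trimethoxyphenyl)-2,3-dihydro-1,4-benzodioxine-6-carbaldehyde F4.
- F4 carries only one phenol, meta to the formyl group, and undergoes a normal Wittig reaction with 4 (toluene, 80 °C). The fallback comes back to the route at 7.

**Third: step 1.** Partial conjugate or over-reduction can occur, and the acid-sensitive electron-rich allylic alcohol can be lost on work-up.

The fallback builds the side chain by olefination and then a chemoselective 1,2-reduction instead of reducing an ester.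
- It sets out from ylide 4, which is condensed with purchased 3,4,5-trimethoxybenzaldehyde F5 (toluene, 90 °C). This gives (E)-3-(3,4,5-trimethoxyphenyl)prop-2-enal F6.
- Luche reduction of F6 (NaBH4, CeCl3·7H2O, MeOH, 0 °C) brings the fallback back to the route at 2.

## Further compounds
F1 | step 3 | (E)-3-[(2R,3R)-8-hydroxy-2-(hydroxymethyl)-3-(3,4,5-trimethoxyphenyl)-2,3-dihydro-1,4-benzodioxin-6-yl]prop-2-enal | COc1cc([C@H]2Oc3cc(/C=C/C=O)cc(O)c3O[C@@H]2CO)cc(OC)c1OC
F2 | step 3 | [(2S,3S)-8-hydroxy-6-[(E)-3-oxoprop-1-enyl]-3-(3,4,5-trimethoxyphenyl)-2,3-dihydro-1,4-benzodioxin-2-yl]methyl acetate | COc1cc([C@@H]2Oc3cc(/C=C/C=O)cc(O)c3O[C@H]2COC(C)=O)cc(OC)c1OC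
F3 | step 2 | 5-hydroxy-3,4-dioxocyclohexa-1,5-diene-1-carbaldehyde | O=CC1=CC(=O)C(=O)C(O)=C1
F4 | step 2 | (2S,3S)-8-hydroxy-2-(hydroxymethyl)-3-(3,4,5-trimethoxyphenyl)-2,3-dihydro-1,4-benzodioxine-6-carbaldehyde | COc1cc([C@@H]2Oc3cc(C=O)cc(O)c3O[C@H]2CO)cc(OC)c1OC
F5 | step 1 | 3,4,5-trimethoxybenzaldehyde (purchased) | COc1cc(C=O)cc(OC)c1OC
F6 | step 1 | (E)-3-(3,4,5-trimethoxyphenyl)prop-2-enal | COc1cc(/C=C/C=O)cc(OC)c1OC
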